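## Structural features

The target is a 2-arylbenzofuran whose ring A (C3a–C7a) is a phloroglucinol-type ring with free hydroxyls at C4 and C6 and a 2-methylbut-3-en-2-yl (1,1-dimethylallyl) group at C7, between O6 and the furan oxygen O1. Furan C2 is bonded to C5' of a 7'-hydroxy-2,2-dimethylchroman, so the inter-ring bond is flanked by the alkyl carbon C4a', and both oxygens of that ring (O1', O7') are meta to it. The target has no stereocentre; the only ones met on the way are the adjacent C2 and C3 of a 2,3-dihydrobenzofuran, and they vanish on aromatisation. The fragile points are the o-(1,1-dimethylallyl)phenol (acid closes it to a trimethyldihydrofuran, heat can rearrange it further, H2 and electrophilic oxidants attack the terminal alkene), the electron-rich benzofuran and the air-sensitive triphenol. The real difficulties are to tell three phenols apart so that only O6 delivers the allyl unit, to place the quaternary benzylic carbon at C7 and not at C5, and to fix the chroman side chain at the right position of a 1,2,3,5-tetrasubstituted benzene. The key step exploits that O1–C2(aryl)–C3–C3a, fused to the 4,6-dioxygenated ring A, is a 5,7-dioxygenated flavanone (O1–C2–C3–C4–C4a) lacking C4. Flavanone C5, C7 and C8 map onto benzofuran C4, C6 and C7, and a 1,2-shift of C4a from C4 to C3 contracts the pyranone to the furan ring; the structures of 13 and 15 were checked against this mapping and are consistent with the target.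

## Logic of the disconnections

**22 ⇒ 21.** Two aryl O–S bonds and one O–acyl bond are put back on the three phenols. The gain is that the acid-sensitive o-(1,1-dimethylallyl)phenol is liberated last and by base alone. The forward step must cleave three groups with hydroxide without touching the alkene or the furan and must be worked up at mild pH.

**21 ⇒ 19.** The C7–C(quaternary) bond is cut and the allyl unit is returned, transposed, to O6 as a 3-methylbut-2-enyl ether. A [3,3] shift builds the hindered quaternary benzylic carbon from a simple ether and turns the allyl unit end for end. The forward step must choose C7 over C5 and must stop at the first rearrangement, which in-situ acylation of the phenol secures.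

**19 ⇒ 18 ⇒ 17.** The O6–allyl bond is cut, then O6 is masked as a benzyl ether. The benzyl group is a placeholder that survives acid, oxidants and sulfonylation and is removed by hydrogenolysis while no alkene is present. This demands that the sulfonates and the benzofuran stay inert to H2 over Pd/C.

**17 ⇒ 16 ⇒ 15.** The furan C2=C3 bond is saturated and a carboxyl carbon is added at C3. This reveals the ester that a ring contraction delivers. The forward steps must hydrolyse a hindered ester beside two sulfonates and then remove CO2 oxidatively so that the ring aromatises.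

**15 ⇒ 13.** The C3–C3a bond is cut and C4–C4a is restored, which expands the dihydrofuran back to a chroman-4-one. The gain is large: a flavanone is available from an aldol condensation of two aromatic halves. The forward step needs ring A to migrate in preference to the C2 aryl group and to dehydrogenation.

**13 ⇒ 12.** Both O–S bonds are cut. The two free phenols of 12 receive the same base-labile, acid- and oxidant-stable group in one operation. The demand is sulfonylation of a hydrogen-bonded 5-OH without opening the flavanone.

**12 ⇒ 10.** The O1–C2 bond is cut (oxa-Michael) and one ortho phenol is masked as a methoxymethyl ether. The flavanone becomes an open chalcone. The forward step removes the acetal with acid and closes the ring; C2 is formed racemic, which is harmless.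

**10 ⇒ 9 + 6.** The Cα=Cβ bond is cut into an acetophenone and an aryl aldehyde of similar size. The demand is a Claisen–Schmidt condensation in the presence of one free meta phenol on the aldehyde.

**9 ⇒ 8 ⇒ 7.** Two O–C bonds are cut. The symmetry of 7 leaves only para against ortho to be distinguished: the para OH becomes O6 of the target, one ortho OH becomes the ring oxygen and the other becomes O4.

**6 ⇒ 4.** The O1'–C2' ether bond and two O–CH3 bonds are cut. Only one phenol lies ortho to the side chain, so ring closure is unambiguous. The forward step must demethylate in the presence of an aldehyde and close a tertiary ether.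

**4 ⇒ 3 ⇒ 1 + 2.** The aryl–C bond of the side chain is cut. The bromine of 1 fixes the chain between the formyl group and one oxygen. An acid-catalysed prenyl annulation of a 5-substituted resorcinol was set aside because it can alkylate either the carbon between the hydroxyls or the one next to the third substituent. The demand is a Heck coupling at a doubly ortho-substituted bromide and a hydrogenation that spares the aldehyde.

## Other disconnections considered

**Alternative 1:** The cut runs through the benzene ring of the chroman (ring C) at C5'–C6' and C4a'–C8a'. Four carbons come from 1-methoxy-1,3-bis(trimethylsilyloxy)buta-1,3-diene A3 and two from the triple bond of the benzofuranyl ynone A2. In the forward step the nucleophilic terminus of A3 would add to the ynone carbon bearing the benzofuran, the ring would close, and loss of methanol and the silyl groups would aromatise the adduct to resorcinol A1. A1 would then have to be cyclised by oxa-Michael addition and deoxygenated at C4'.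
- In its favour: the 1,2,3,5 pattern of ring C is dictated by the polarity of both partners, no stereocentre is formed, no carbon is discarded as CO2, and the prenyl ether is already on ring A.
- Against it: A1 carries a C4' carbonyl that the target lacks. Removing it means acid, H2 or hot hydrazine in a molecule with a prenyl ether, a methoxymethyl acetal and a benzofuran. The enone of A2 is a second acceptor for the diene. A2 still needs O4 and O6 differentiated. The acetal must come off with acid either before the Claisen step (prenyl ether at risk) or after it (the allylphenol at risk).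
- Comparison: on regiocontrol of ring C it is the equal of the halogen-directed route to 6. On atom economy and the absence of transient stereocentres it is the better. On mechanism both rely on known reaction types untested on this pattern. The step count should be close, since the deoxygenation costs about what steps 10 and 11 cost. The chosen plan is preferred because its end game runs under base only.

**Alternative 2:** The cut is the furan C2–C3 bond; O1–C2 already exists in the aryl benzyl ether A5. In the forward step t-Bu-P4 would deprotonate the ArCH2O carbon, the carbanion would add to the neighbouring formyl group, and dehydration would give A4, the tris(methoxymethyl) ether of the target.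
- In its favour: it is the most convergent plan. Two aromatic halves are joined by an etherification and cyclised in one more step, with no redox change, no extruded carbon and no stereocentre. Aldehyde 6 could be reused after conversion to a benzylic halide. It should be several steps shorter, so it is better in step economy.
- Against it: the formyl group of A5 lies between two ortho oxygens and is a poor electrophile, and the benzylic C–H sits on an electron-rich ring and is weakly acidic. The phenol to be alkylated on the way to A5 lies between a formyl and a tert-alkyl group. The 1,1-dimethylallyl group must be installed before the etherification, so the Claisen question is only moved earlier. A4 can be deprotected only with acid, which the o-(1,1-dimethylallyl)phenol tolerates least.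
- Comparison: better in convergence and length; equal in the certainty of the ring-forming step (known type, unproven on so donor-rich a pair); worse in the end game, where the chosen plan uses base.

**Alternative 3:** The cut removes three bonds of ring A (C3a–C4, C4–C5, C6–C7). Ring A is grown onto a pre-formed 2-arylfuran from the two-carbon unit of diazoketone A7 and the two carbons of (triisopropylsilyloxy)ethyne A8. In the forward step, photochemical Wolff rearrangement of A7, cycloaddition with A8, four-electron ring opening and six-electron closure onto furan C3 would give A6.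
- In its favour: O4 (free hydroxyl) and O6 (silyl ether) emerge differentiated by the mechanism, which is better than the selective mono-benzylation of step 4. No carbon is discarded and no stereocentre is formed.
- Against it: A7 needs diazoketone chemistry on a 5-arylfuroic acid. A8 is a labile terminal siloxyalkyne. The electrocyclisation must use the furan 2,3-bond and give up furan aromaticity transiently. After A6, O4 still has to be capped, O6 desilylated, prenylated and rearranged, so the end game is as long as steps 12–15 and meets the same C5/C7 question. The acetal on O7' again calls for acid unless exchanged.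
- Comparison: better in O4/O6 differentiation and atom economy; equal in end-game length and overall step count; weaker in reagent handling and in the demand placed on the ring closure.

Key step: step 9

Assumptions: 2-bromo-3,5-dimethoxybenzaldehyde (1) is taken as a catalogue compound; it is otherwise one bromination away from 3,5-dimethoxybenzaldehyde. Compounds 12–16 are racemic and each is drawn as one enantiomer. Ts = 4-methylbenzenesulfonyl.

## Route

**Step 1**
Reactants: 1 2-bromo-3,5-dimethoxybenzaldehyde; 2 2-methylbut-3-en-2-ol
Product: 3 (E)-2-(3-hydroxy-3-methylbut-1-en-1-yl)-3,5-dimethoxybenzaldehyde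
Conditions: Pd(OAc)2 (5 mol %), P(o-tol)3 (10 mol %), Et3N, DMF, 100 °C
Reagents that add atoms: none
Why: Mizoroki–Heck reaction: oxidative addition of the bromide to zerovalent palladium, insertion at the unsubstituted alkene carbon and syn β-hydride elimination give the E alkene. The bromine fixes the chain between the formyl group and O3, so no regioisomer of the later chroman can arise.

**Step 2**
Reactants: 3 (E)-2-(3-hydroxy-3-methylbut-1-en-1-yl)-3,5-dimethoxybenzaldehyde
Product: 4 2-(3-hydroxy-3-methylbutyl)-3,5-dimethoxybenzaldehyde
Conditions: H2 (1 atm), 5% Pd/C, EtOAc, rt, stopped after 1 equiv H2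
Reagents that add atoms: none
Why: Heterogeneous hydrogenation of a disubstituted styrenyl alkene should be much faster at 1 atm than reduction of a hindered, electron-rich aryl aldehyde.

**Step 3**
Reactants: 4 2-(3-hydroxy-3-methylbutyl)-3,5-dimethoxybenzaldehyde
Product: 6 7-hydroxy-2,2-dimethylchroman-5-carbaldehyde, via tertiary bromide 5 (not isolated)
Conditions: BBr3 (5 equiv), CH2Cl2, −78 °C → rt; H2O, 0 °C; then p-TsOH·H2O (cat.), PhMe, 80 °C
Reagents that add atoms: boron tribromide, BrB(Br)Br (source of the bromine in intermediate 5; none of its atoms remain in 6)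
Why: Lewis-acid cleavage of both aryl methyl ethers, with conversion of the tertiary alcohol to the tertiary bromide, is followed by capture of the tertiary cation by the only phenol ortho to the chain (intramolecular etherification to the six-membered ring). The acid finish returns any open-chain bromide or alkene to the chroman, which is the thermodynamic product.

**Step 4**
Reactants: 7 2,4,6-trihydroxyacetophenone
Product: 8 1-[4-(benzyloxy)-2,6-dihydroxyphenyl]ethanone
Conditions: BnBr (1.0 equiv), K2CO3 (1.05 equiv), DMF, 0 °C → rt
Reagents that add atoms: benzyl bromide, BrCc1ccccc1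
Why: Williamson etherification. The para hydroxyl is the most acidic and the only one not engaged in a hydrogen bond to the acetyl group, so one equivalent of base and halide should alkylate it preferentially.

**Step 5**
Reactants: 8 1-[4-(benzyloxy)-2,6-dihydroxyphenyl]ethanone
Product: 9 1-[4-(benzyloxy)-2-hydroxy-6-(methoxymethoxy)phenyl]ethanone
Conditions: MOMCl (1.1 equiv), i-Pr2NEt, CH2Cl2, 0 °C
Reagents that add atoms: chloromethyl methyl ether, COCCl
Why: Acetal ether formation at one of the two equivalent ortho hydroxyls. The remaining one is then locked in a strong hydrogen bond to the ketone and stays free.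

**Step 6**
Reactants: 9 1-[4-(benzyloxy)-2-hydroxy-6-(methoxymethoxy)phenyl]ethanone; 6 7-hydroxy-2,2-dimethylchroman-5-carbaldehyde
Product: 10 (E)-1-[4-(benzyloxy)-2-hydroxy-6-(methoxymethoxy)phenyl]-3-(7-hydroxy-2,2-dimethylchroman-5-yl)prop-2-en-1-one
Conditions: KOH (50% aq), EtOH, rt; then 1 M HCl
Reagents that add atoms: none
Why: Claisen–Schmidt condensation (aldol addition, then E1cB dehydration to the E enone). The acetal on one ortho oxygen avoids the unreactive dianion of a 2,6-dihydroxyacetophenone, and the phenoxide of 6 is meta to the formyl group and does not deactivate it by resonance.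

**Step 7**
Reactants: 10 (E)-1-[4-(benzyloxy)-2-hydroxy-6-(methoxymethoxy)phenyl]-3-(7-hydroxy-2,2-dimethylchroman-5-yl)prop-2-en-1-one
Product: 12 rac-7-(benzyloxy)-5-hydroxy-2-(7-hydroxy-2,2-dimethylchroman-5-yl)chroman-4-one, via dihydroxychalcone 11 (not isolated)
Conditions: 3 M HCl, MeOH/THF, 50 °C; then NaOAc, EtOH, reflux
Reagents that add atoms: none
Why: Acidic acetal cleavage frees the second ortho phenol, and 2',6'-dihydroxychalcones close readily by 6-endo oxa-Michael addition to 5-hydroxyflavanones. C2 is formed without control (racemic) and is erased in step 11.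

**Step 8**
Reactants: 12 rac-7-(benzyloxy)-5-hydroxy-2-(7-hydroxy-2,2-dimethylchroman-5-yl)chroman-4-one
Product: 13 rac-7-(benzyloxy)-2-[2,2-dimethyl-7-(tosyloxy)chroman-5-yl]-5-(tosyloxy)chroman-4-one
Conditions: TsCl (2.6 equiv), Et3N, DMAP (0.2 equiv), CH2Cl2, 0 °C → rt
Reagents that add atoms: 4-methylbenzenesulfonyl chloride, Cc1ccc(S(=O)(=O)Cl)cc1
Why: DMAP-catalysed sulfonylation of both phenols. An amine base at rt, rather than carbonate at reflux, limits retro-oxa-Michael opening of the flavanone, and the sulfonates tolerate the acid, oxidant, hydrogenolysis and heat that follow and fall to base at the end.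

**Step 9**
Reactants: 13 rac-7-(benzyloxy)-2-[2,2-dimethyl-7-(tosyloxy)chroman-5-yl]-5-(tosyloxy)chroman-4-one
Product: 15 methyl rac-trans-6-(benzyloxy)-2-[2,2-dimethyl-7-(tosyloxy)chroman-5-yl]-4-(tosyloxy)-2,3-dihydrobenzofuran-3-carboxylate, via enol ether 14 (not isolated)
Conditions: PhI(OAc)2 (1.3 equiv), conc. H2SO4 (0.5 equiv), HC(OMe)3, rt
Reagents that add atoms: trimethyl orthoformate, COC(OC)OC (the methoxy group of 14 and of the ester in 15)
Why: Acid and the orthoformate convert the C4 ketone of 13 into enol ether 14, whose C3 is attacked by the electrophilic trivalent iodine of PhI(OAc)2 on the face away from the C2 aryl group, after which methanol adds to the oxocarbenium ion to give a C4 dimethyl ketal bearing a C3–I(Ph)OAc group. Reductive loss of iodobenzene is assisted by a 1,2-shift of the ring A carbon C4a from C4 to C3 through a bridged phenonium-type transition state, which forms the C3–C3a bond and leaves C4 as a dialkoxycarbenium ion that collapses to the methyl ester. The five-membered ring is therefore not closed by a cyclisation but arises by contraction of the pyranone (a semipinacol-type 1,2-aryl shift), the closest known reaction being the oxidative rearrangement of flavanones and aryl alkyl ketones with hypervalent iodine or Tl(NO3)3 in trimethyl orthoformate. C2 keeps its configuration and C3 is set trans to the C2 aryl group, both by the anti approach of the iodane with invertive migration and because the C3–H next to the ester can equilibrate under the acid to the less crowded trans isomer; 13 being racemic, 15 is the racemic trans ester, and both centres are erased in step 11. The step needs chemoselectivity for migration of ring A over migration of the C2 aryl group (the isoflavone pathway) and over plain dehydrogenation to the flavone. Ring A has a para benzyloxy group and an ortho ring oxygen that stabilise the bridged cation, whereas the C2 aryl ring carries both its oxygens meta to the carbon that would migrate, one of them as an electron-poor sulfonate, and so should migrate poorly. The sulfonates and the benzyl ether also keep the phenols from oxidation and are stable to H2SO4 and methanol.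

**Step 10**
Reactants: 15 methyl rac-trans-6-(benzyloxy)-2-[2,2-dimethyl-7-(tosyloxy)chroman-5-yl]-4-(tosyloxy)-2,3-dihydrobenzofuran-3-carboxylate
Product: 16 rac-trans-6-(benzyloxy)-2-[2,2-dimethyl-7-(tosyloxy)chroman-5-yl]-4-(tosyloxy)-2,3-dihydrobenzofuran-3-carboxylic acid
Conditions: LiOH·H2O (3 equiv), THF/H2O 3:1, 0 °C → rt; then 1 M HCl
Reagents that add atoms: lithium hydroxide, [Li+].[OH-] (the hydroxyl oxygen of the carboxylic acid)
Why: Saponification by acyl–oxygen cleavage; aryl sulfonates should survive hydroxide at rt. Opening of the ring from the ester enolate would be a reverse 5-endo process and is stereoelectronically disfavoured, and epimerisation at C3 is of no consequence.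

**Step 11**
Reactants: 16 rac-trans-6-(benzyloxy)-2-[2,2-dimethyl-7-(tosyloxy)chroman-5-yl]-4-(tosyloxy)-2,3-dihydrobenzofuran-3-carboxylic acid
Product: 17 6-(benzyloxy)-2-[2,2-dimethyl-7-(tosyloxy)chroman-5-yl]-4-(tosyloxy)benzofuran
Conditions: Pb(OAc)4 (1.3 equiv), Cu(OAc)2 (10 mol %), pyridine (2 equiv), PhH, 80 °C
Reagents that add atoms: none
Why: Kochi oxidative decarboxylation: the lead carboxylate loses CO2 to a benzylic C3 radical, which the copper salt oxidises to a cation stabilised by the para benzyloxy group. Loss of the C2 proton then gives the aromatic furan and removes both stereocentres.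

**Step 12**
Reactants: 17 6-(benzyloxy)-2-[2,2-dimethyl-7-(tosyloxy)chroman-5-yl]-4-(tosyloxy)benzofuran
Product: 18 2-[2,2-dimethyl-7-(tosyloxy)chroman-5-yl]-4-(tosyloxy)benzofuran-6-ol
Conditions: H2 (1 atm), 10% Pd/C, EtOAc/THF, rt
Reagents that add atoms: none
Why: Hydrogenolysis of the benzyl ether; aryl sulfonates and the 2-arylbenzofuran double bond should be inert at 1 atm. The step is placed before any alkene is present.

**Step 13**
Reactants: 18 2-[2,2-dimethyl-7-(tosyloxy)chroman-5-yl]-4-(tosyloxy)benzofuran-6-ol
Product: 19 2-[2,2-dimethyl-7-(tosyloxy)chroman-5-yl]-6-(3-methylbut-2-enyloxy)-4-(tosyloxy)benzofuran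
Conditions: prenyl bromide (1.3 equiv), K2CO3, acetone, 50 °C
Reagents that add atoms: 1-bromo-3-methylbut-2-ene, CC(C)=CCBr
Why: Williamson O-allylation of the only free phenol with a mild base that leaves the sulfonates intact.

**Step 14**
Reactants: 19 2-[2,2-dimethyl-7-(tosyloxy)chroman-5-yl]-6-(3-methylbut-2-enyloxy)-4-(tosyloxy)benzofuran
Product: 21 2-[2,2-dimethyl-7-(tosyloxy)chroman-5-yl]-7-(2-methylbut-3-en-2-yl)-4-(tosyloxy)benzofuran-6-yl butanoate, via free phenol 20 (not isolated)
Conditions: PhNEt2, (n-PrCO)2O (5 equiv), 190 °C, Ar
Reagents that add atoms: butanoic anhydride, CCCC(=O)OC(=O)CCC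
Why: Aromatic Claisen rearrangement ([3,3]) with inversion of the allyl unit gives the 1,1-dimethylallyl group. C7 should be preferred over C5 because the C6–C7 bond of a benzofuran has the higher double-bond character and C5 is crowded by the 4-tosyloxy group, and the para position is a ring-fusion carbon, so no onward Cope shift is possible. Acylation of phenol 20 as it forms suppresses the abnormal Claisen rearrangement and ring closure onto the alkene.

**Step 15**
Reactants: 21 2-[2,2-dimethyl-7-(tosyloxy)chroman-5-yl]-7-(2-methylbut-3-en-2-yl)-4-(tosyloxy)benzofuran-6-yl butanoate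
Product: 22 2-(7-hydroxy-2,2-dimethylchroman-5-yl)-7-(2-methylbut-3-en-2-yl)benzofuran-4,6-diol (CNP0300714.0)
Conditions: KOH (10 equiv), EtOH/H2O 4:1 (degassed), reflux, Ar; then 1 M HCl to pH 5, 0 °C
Reagents that add atoms: none
Why: Alkaline hydrolysis of the ester and sulfur–oxygen cleavage of both aryl sulfonates by hydroxide. Base is used because the o-(1,1-dimethylallyl)phenol cyclises under acid, and the alkene, the chroman and the benzofuran are inert to hydroxide; oxygen is excluded to protect the triphenol.

## Compound list

1 | 2-bromo-3,5-dimethoxybenzaldehyde | O=Cc1cc(OC)cc(OC)c1Br | starting material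
2 | 2-methylbut-3-en-2-ol | C=CC(C)(C)O | starting material
3 | (E)-2-(3-hydroxy-3-methylbut-1-en-1-yl)-3,5-dimethoxybenzaldehyde | O=Cc1cc(OC)cc(OC)c1/C=C/C(C)(C)O | intermediate
4 | 2-(3-hydroxy-3-methylbutyl)-3,5-dimethoxybenzaldehyde | O=Cc1cc(OC)cc(OC)c1CCC(C)(C)O | intermediate
5 | 2-(3-bromo-3-methylbutyl)-3,5-dihydroxybenzaldehyde | O=Cc1cc(O)cc(O)c1CCC(C)(C)Br | intermediate (not isolated)
6 | 7-hydroxy-2,2-dimethylchroman-5-carbaldehyde | O=Cc1cc(O)cc2c1CCC(C)(C)O2 | intermediate
7 | 2,4,6-trihydroxyacetophenone | CC(=O)c1c(O)cc(O)cc1O | starting material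
8 | 1-[4-(benzyloxy)-2,6-dihydroxyphenyl]ethanone | CC(=O)c1c(O)cc(OCc2ccccc2)cc1O | intermediate
9 | 1-[4-(benzyloxy)-2-hydroxy-6-(methoxymethoxy)phenyl]ethanone | CC(=O)c1c(O)cc(OCc2ccccc2)cc1OCOC | intermediate
10 | (E)-1-[4-(benzyloxy)-2-hydroxy-6-(methoxymethoxy)phenyl]-3-(7-hydroxy-2,2-dimethylchroman-5-yl)prop-2-en-1-one | O=C(/C=C/c1cc(O)cc2c1CCC(C)(C)O2)c1c(O)cc(OCc2ccccc2)cc1OCOC | intermediate
11 | (E)-1-[4-(benzyloxy)-2,6-dihydroxyphenyl]-3-(7-hydroxy-2,2-dimethylchroman-5-yl)prop-2-en-1-one | O=C(/C=C/c1cc(O)cc2c1CCC(C)(C)O2)c1c(O)cc(OCc2ccccc2)cc1O | intermediate (not isolated)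
12 | rac-7-(benzyloxy)-5-hydroxy-2-(7-hydroxy-2,2-dimethylchroman-5-yl)chroman-4-one (one enantiomer drawn) | O=C1C[C@@H](c2cc(O)cc3c2CCC(C)(C)O3)Oc2cc(OCc3ccccc3)cc(O)c12 | intermediate
13 | rac-7-(benzyloxy)-2-[2,2-dimethyl-7-(tosyloxy)chroman-5-yl]-5-(tosyloxy)chroman-4-one (one enantiomer drawn) | O=C1C[C@@H](c2cc(OS(=O)(=O)c3ccc(C)cc3)cc3c2CCC(C)(C)O3)Oc2cc(OCc3ccccc3)cc(OS(=O)(=O)c3ccc(C)cc3)c12 | intermediate
14 | rac-7-(benzyloxy)-4-methoxy-2-[2,2-dimethyl-7-(tosyloxy)chroman-5-yl]-5-(tosyloxy)-2H-chromene (one enantiomer drawn) | COC1=C[C@@H](c2cc(OS(=O)(=O)c3ccc(C)cc3)cc3c2CCC(C)(C)O3)Oc2cc(OCc3ccccc3)cc(OS(=O)(=O)c3ccc(C)cc3)c12 | intermediate (not isolated)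
15 | methyl rac-trans-6-(benzyloxy)-2-[2,2-dimethyl-7-(tosyloxy)chroman-5-yl]-4-(tosyloxy)-2,3-dihydrobenzofuran-3-carboxylate (one enantiomer drawn) | COC(=O)[C@@H]1[C@@H](c2cc(OS(=O)(=O)c3ccc(C)cc3)cc3c2CCC(C)(C)O3)Oc2cc(OCc3ccccc3)cc(OS(=O)(=O)c3ccc(C)cc3)c12 | intermediate
16 | rac-trans-6-(benzyloxy)-2-[2,2-dimethyl-7-(tosyloxy)chroman-5-yl]-4-(tosyloxy)-2,3-dihydrobenzofuran-3-carboxylic acid (one enantiomer drawn) | OC(=O)[C@@H]1[C@@H](c2cc(OS(=O)(=O)c3ccc(C)cc3)cc3c2CCC(C)(C)O3)Oc2cc(OCc3ccccc3)cc(OS(=O)(=O)c3ccc(C)cc3)c12 | intermediate
17 | 6-(benzyloxy)-2-[2,2-dimethyl-7-(tosyloxy)chroman-5-yl]-4-(tosyloxy)benzofuran | c1c(OCc2ccccc2)cc(OS(=O)(=O)c2ccc(C)cc2)c2cc(-c3cc(OS(=O)(=O)c4ccc(C)cc4)cc4c3CCC(C)(C)O4)oc12 | intermediate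
18 | 2-[2,2-dimethyl-7-(tosyloxy)chroman-5-yl]-4-(tosyloxy)benzofuran-6-ol | Oc1cc(OS(=O)(=O)c2ccc(C)cc2)c2cc(-c3cc(OS(=O)(=O)c4ccc(C)cc4)cc4c3CCC(C)(C)O4)oc2c1 | intermediate
19 | 2-[2,2-dimethyl-7-(tosyloxy)chroman-5-yl]-6-(3-methylbut-2-enyloxy)-4-(tosyloxy)benzofuran | CC(C)=CCOc1cc(OS(=O)(=O)c2ccc(C)cc2)c2cc(-c3cc(OS(=O)(=O)c4ccc(C)cc4)cc4c3CCC(C)(C)O4)oc2c1 | intermediate
20 | 2-[2,2-dimethyl-7-(tosyloxy)chroman-5-yl]-7-(2-methylbut-3-en-2-yl)-4-(tosyloxy)benzofuran-6-ol | C=CC(C)(C)c1c(O)cc(OS(=O)(=O)c2ccc(C)cc2)c2cc(-c3cc(OS(=O)(=O)c4ccc(C)cc4)cc4c3CCC(C)(C)O4)oc12 | intermediate (not isolated)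
21 | 2-[2,2-dimethyl-7-(tosyloxy)chroman-5-yl]-7-(2-methylbut-3-en-2-yl)-4-(tosyloxy)benzofuran-6-yl butanoate | C=CC(C)(C)c1c(OC(=O)CCC)cc(OS(=O)(=O)c2ccc(C)cc2)c2cc(-c3cc(OS(=O)(=O)c4ccc(C)cc4)cc4c3CCC(C)(C)O4)oc12 | intermediate
22 | 2-(7-hydroxy-2,2-dimethylchroman-5-yl)-7-(2-methylbut-3-en-2-yl)benzofuran-4,6-diol | C=CC(C)(C)c1c(O)cc(O)c2cc(-c3cc(O)cc4c3CCC(C)(C)O4)oc12 | target

## Step count and risks

Total: 15 steps. Longest linear sequence: 13 steps (steps 1–3 and 6–15); the acetophenone branch (steps 4 and 5) joins at step 6.

**Step 9 (key step).** Most likely to go wrong: slow ketalisation of the C4 carbonyl beside the peri tosyloxy group, so that the iodane instead effects dehydrogenation or α-methoxylation, or a competing shift of the C2 aryl group along the isoflavone pathway. Changing the oxidant to Tl(NO3)3 would alter only the conditions. The fallback keeps the same bond changes but reaches them through a carbene. It sets out from 13: heating with Me2NCH(OMe)2 in PhMe should give the enaminone rac-(E)-7-(benzyloxy)-3-[(dimethylamino)methylidene]-2-[2,2-dimethyl-7-(tosyloxy)chroman-5-yl]-5-(tosyloxy)chroman-4-one F1. Diazo transfer from TsN3 in MeCN should then give rac-7-(benzyloxy)-3-diazo-2-[2,2-dimethyl-7-(tosyloxy)chroman-5-yl]-5-(tosyloxy)chroman-4-one F2. Irradiation of F2 in methanol should trigger a Wolff rearrangement in which C4a again moves from C4 to C3, and methanol traps the ketene. The fallback returns to the route at 15; the cis/trans ratio does not matter.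

**Step 14.** Most likely to go wrong: rearrangement toward C5 instead of C7, or onward reaction of the liberated phenol (abnormal Claisen rearrangement, ring closure onto the alkene, loss of the allyl group) before it is acylated at 190 °C. The fallback sets out from 19 and replaces the thermal, trapped process by a Lewis-acid-catalysed [3,3] shift with Eu(fod)3 (10 mol %) in CHCl3 or PhCl at 60–80 °C, without acylation. Phenol 20 is then isolated and put directly under the conditions of step 15, so the fallback returns at 22 and omits 21 (no new compound, F0).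

**Step 11.** Most likely to go wrong: capture of the C3 cation by acetate instead of proton loss, slow ligand exchange of the hindered acid at lead, or over-oxidation of the electron-rich benzofuran and benzylic positions by excess oxidant. The fallback separates decarboxylation from oxidation and sets out from 16. Coupling with N-hydroxypyridine-2-thione (DCC, DMAP cat., CH2Cl2, dark) should give the Barton ester 2-thioxopyridin-1(2H)-yl rac-trans-6-(benzyloxy)-2-[2,2-dimethyl-7-(tosyloxy)chroman-5-yl]-4-(tosyloxy)-2,3-dihydrobenzofuran-3-carboxylate F3. Photolysis with t-BuSH should give, by reductive radical decarboxylation, rac-6-(benzyloxy)-2-[2,2-dimethyl-7-(tosyloxy)chroman-5-yl]-4-(tosyloxy)-2,3-dihydrobenzofuran F4. DDQ in PhMe at 80 °C should dehydrogenate F4, returning to the route at 17.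

**Step 3.** Most likely to go wrong: reopening of the tertiary aryl ether by excess BBr3 with elimination of the tertiary bromide, or degradation of the electron-rich hydroxy aldehyde under HBr. The fallback changes the order so that BBr3 meets neither the tertiary alcohol nor the chroman. It sets out from 1, which is demethylated first (BBr3, CH2Cl2) to 2-bromo-3,5-dihydroxybenzaldehyde F5. Heck coupling of F5 with 2 (Pd(OAc)2, P(o-tol)3, Et3N, DMF) should give (E)-3,5-dihydroxy-2-(3-hydroxy-3-methylbut-1-en-1-yl)benzaldehyde F6. Hydrogenation (H2, Pd/C, EtOAc) should give 3,5-dihydroxy-2-(3-hydroxy-3-methylbutyl)benzaldehyde F7, and catalytic p-TsOH in PhMe at 80 °C closes the ring, returning to the route at 6.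

**Step 10.** Most likely to go wrong: hydroxide attack at sulfur of the sulfonates, above all the one ortho to the reacting centre, competing with slow hydrolysis of a hindered ester. The fallback sets out from 15 and cleaves the ester at the methyl carbon instead of the carbonyl: LiI in EtOAc or pyridine at reflux (SN2 demethylation), then dilute acid, returning at 16 (no new compound, F0).

## Further compounds

F1 | step 9 | rac-(E)-7-(benzyloxy)-3-[(dimethylamino)methylidene]-2-[2,2-dimethyl-7-(tosyloxy)chroman-5-yl]-5-(tosyloxy)chroman-4-one | O=C1/C(=C/N(C)C)[C@@H](c2cc(OS(=O)(=O)c3ccc(C)cc3)cc3c2CCC(C)(C)O3)Oc2cc(OCc3ccccc3)cc(OS(=O)(=O)c3ccc(C)cc3)c12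
F2 | step 9 | rac-7-(benzyloxy)-3-diazo-2-[2,2-dimethyl-7-(tosyloxy)chroman-5-yl]-5-(tosyloxy)chroman-4-one | O=C1C(=[N+]=[N-])[C@@H](c2cc(OS(=O)(=O)c3ccc(C)cc3)cc3c2CCC(C)(C)O3)Oc2cc(OCc3ccccc3)cc(OS(=O)(=O)c3ccc(C)cc3)c12
F0 | step 14 | none | none
F3 | step 11 | 2-thioxopyridin-1(2H)-yl rac-trans-6-(benzyloxy)-2-[2,2-dimethyl-7-(tosyloxy)chroman-5-yl]-4-(tosyloxy)-2,3-dihydrobenzofuran-3-carboxylate | O=C(On1ccccc1=S)[C@@H]1[C@@H](c2cc(OS(=O)(=O)c3ccc(C)cc3)cc3c2CCC(C)(C)O3)Oc2cc(OCc3ccccc3)cc(OS(=O)(=O)c3ccc(C)cc3)c12
F4 | step 11 | rac-6-(benzyloxy)-2-[2,2-dimethyl-7-(tosyloxy)chroman-5-yl]-4-(tosyloxy)-2,3-dihydrobenzofuran | C1[C@@H](c2cc(OS(=O)(=O)c3ccc(C)cc3)cc3c2CCC(C)(C)O3)Oc2cc(OCc3ccccc3)cc(OS(=O)(=O)c3ccc(C)cc3)c12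
F5 | step 3 | 2-bromo-3,5-dihydroxybenzaldehyde | O=Cc1cc(O)cc(O)c1Br
F6 | step 3 | (E)-3,5-dihydroxy-2-(3-hydroxy-3-methylbut-1-en-1-yl)benzaldehyde | O=Cc1cc(O)cc(O)c1/C=C/C(C)(C)O
F7 | step 3 | 3,5-dihydroxy-2-(3-hydroxy-3-methylbutyl)benzaldehyde | O=Cc1cc(O)cc(O)c1CCC(C)(C)O
F0 | step 10 | none | none
A1 | alternative 1 | 1-{2,4-dihydroxy-6-[4-(methoxymethoxy)-6-(3-methylbut-2-enyloxy)benzofuran-2-yl]phenyl}-3-methylbut-2-en-1-one | CC(C)=CC(=O)c1c(O)cc(O)cc1-c1cc2c(OCOC)cc(OCC=C(C)C)cc2o1
A2 | alternative 1 | 1-[4-(methoxymethoxy)-6-(3-methylbut-2-enyloxy)benzofuran-2-yl]-5-methylhex-4-en-1-yn-3-one | CC(C)=CC(=O)C#Cc1cc2c(OCOC)cc(OCC=C(C)C)cc2o1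
A3 | alternative 1 | 1-methoxy-1,3-bis(trimethylsilyloxy)buta-1,3-diene (ketene acetal geometry not defined) | COC(O[Si](C)(C)C)=CC(=C)O[Si](C)(C)C
A4 | alternative 2 | 4,6-bis(methoxymethoxy)-2-[7-(methoxymethoxy)-2,2-dimethylchroman-5-yl]-7-(2-methylbut-3-en-2-yl)benzofuran | C=CC(C)(C)c1c(OCOC)cc(OCOC)c2cc(-c3cc(OCOC)cc4c3CCC(C)(C)O4)oc12
A5 | alternative 2 | 4,6-bis(methoxymethoxy)-2-{[7-(methoxymethoxy)-2,2-dimethylchroman-5-yl]methoxy}-3-(2-methylbut-3-en-2-yl)benzaldehyde | O=Cc1c(OCOC)cc(OCOC)c(C(C)(C)C=C)c1OCc1cc(OCOC)cc2c1CCC(C)(C)O2
A6 | alternative 3 | 2-[7-(methoxymethoxy)-2,2-dimethylchroman-5-yl]-6-(triisopropylsilyloxy)benzofuran-4-ol | Oc1cc(O[Si](C(C)C)(C(C)C)C(C)C)cc2oc(-c3cc(OCOC)cc4c3CCC(C)(C)O4)cc12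
A7 | alternative 3 | 2-diazo-1-{5-[7-(methoxymethoxy)-2,2-dimethylchroman-5-yl]furan-2-yl}ethanone | [N-]=[N+]=CC(=O)c1ccc(-c2cc(OCOC)cc3c2CCC(C)(C)O3)o1
A8 | alternative 3 | (triisopropylsilyloxy)ethyne | C#CO[Si](C(C)C)(C(C)C)C(C)C
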